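A small charge of E, 0.24 mM against 0.064 M of L in violet and in grey, has to go round many times, so you reckon these flasks by the catalyst's balance: each E must make 267 rounds to finish the L, while X, bound to the catalyst, can hold at most 0.375% of the L. The X column, with its scatter of 2 percentage points, therefore tells you nothing, and the lead lies between L and Q.

all flasks: E 0.24 mM; G 0.22 mM

| run | L | temperature | remark | time |
|---|---|---|---|---|
| Saturday's | 0.043 M | 5 °C | run made earlier |  |
| Wednesday's | 0.096 M | 24 °C | run made earlier |  |
| violet | 0.064 M | 20 °C |  | 1.5 h |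
| grey | 0.064 M | 28 °C |  | 1.5 h |

- Saturday's (time / h: Q / %, L / %, X / %): 0.200: 3, 96, 3; 0.667: 5, 92, 1; 1.00: 10, 92, 3; 2.00: 16, 83, 0; 3.00: 24, 74, 0
- Wednesday's (time / min: Q / %, L / %, X / %): 6.00: 5, 97, 1; 20.0: 15, 89, 1; 30.0: 16, 82, 4; 50.0: 27, 72, 2; 60.0: 36, 67, 0; 90.0: 47, 49, 1

(each reading ± 2 percentage points)

1. which of these there is most of at the end, counted by the L in it, violet (L / X / Q)
2. which of these there is most of at the end, counted by the L in it, grey (L / X / Q)
3. how much there is at the end of the one of these that leads, in percent of the L charged: violet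
4. how much there is at the end of the one of these that leads, in percent of the L charged: grey

Wednesday's last reading gives a turnover rate (turnover frequency) of 125 h⁻¹ and Saturday's 14.3 h⁻¹. Between the two temperatures that means an activation energy of 78.4 kJ mol⁻¹ if the pace is flat in L (zero order), or 55.4 kJ mol⁻¹ if it goes in proportion to L. The flat reading gives, at 20 °C, 81.3 h⁻¹ for violet's turnover rate, the Q made per hour for each E charged, and 191 h⁻¹ for grey at 28 °C. Over 1.5 h grey's pace gives 286 rounds, more than the 267 it needs, so on this reckoning a flat pace finishes grey's L; that is the high end of my bracket, and proportion gives the low end. But Wednesday's readings show the flat pace only down to 47.0 mM of L, so I tighten by my own choice: flat down to there, proportional below. I commit to the middle column.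

| Leader at the end | Proportional | Flat, then proportional | Flat throughout | Forecast |
|---|---|---|---|---|
| Violet, L | 62.7% | 56.6% | 54.3% | 55% |
| Grey, Q | 57.5% | 75.6% | 100% | 85% |

The forecast, on the grounds “That looks close to zero order, a saturated catalyst”, names the same leaders as my middle column, and both its numbers stand inside my outer columns but on the flat side of the middle one: 55% is less than my 56.6% for violet, and 85% is more than my 75.6% for grey.

    L + E ⇌ X (K = 580 M⁻¹, k = 100 M⁻¹ min⁻¹, Ea = 60.0 kJ mol⁻¹, ΔH = −15.0 kJ mol⁻¹)
    X → E + Q (k = 3.00 min⁻¹, Ea = 75.0 kJ mol⁻¹)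
    E → Z (k = 3.40 × 10⁻⁵ min⁻¹, Ea = 108 kJ mol⁻¹)
    E + G ⇌ J, settled at all times (K = 7600 M⁻¹, ΔH = 2.00 kJ mol⁻¹)
    (constants at 20 °C)

Violet ends with L at 57.2% and grey with Q at 72.8%, which is 12 points under the forecast. In grey, X goes from 31.8% of the catalyst charged at 0.750 h to 19.1% at 1.50 h. Violet's turnover rate, averaged over its 1.5 h, comes out at 75.9 h⁻¹, against the 81.3 h⁻¹ reckoned. A further flask, like violet but with E at 9.6 × 10⁻⁴ M, needs 66.7 rounds, and 81.3 h⁻¹ over 1.5 h offers 122, more than that; that flask ends with Q at 99.0%.

The data were generated by integration with made-up constants; scatter was added.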